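Assumption: intermediates carry the briarane numbering of the target (C1–C20; lactone C7–O–C19; Me18 on C17); "as in 27" means the same spatial arrangement as in the target SMILES.

**Retrosynthetic overview**
- Target ⇐ acid-triggered transannular C1–C10 closure of a 14-membered cembranoid: the Z-allylic tertiary C1-OH ionises, E-C10=C11 attacks, and the 12-acetate traps C11 (sets C1, C10, C11; gives 11-OH/12-OAc).
- Cembranoid ⇐ Lindlar reduction of a 13-yne; γ-lactone by translactonisation; 14-membered ring closed at C4–C5 (vinyl iodide + alkyl iodide, Ni reductive coupling).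
- Seco chain ⇐ asymmetric alkynylation (C12–C13) of a C5–C12 enal with a C1–C4/C13–C14 alkyne.
- Enal ⇐ diacetone-D-glucose (C6–C10; C7 and C9 from sugar C2 and C4) + (R)-lactate dioxolanone (C17–C19) by aldol at the 3-ulose (C8); alkyne ⇐ D-tartrate acetonide (C2, C3).
- Ring order: 14-membered carbocycle → γ-lactone → cyclohexene (transannular), giving the bicyclo[8.4.0] core.

**Route**

Step 1
Reactants: 1 dimethyl (4S,5S)-2,2-dimethyl-1,3-dioxolane-4,5-dicarboxylate (dimethyl 2,3-O-isopropylidene-D-tartrate)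
Product: 2 methyl (4S,5R)-5-(hydroxymethyl)-2,2-dimethyl-1,3-dioxolane-4-carboxylate
Conditions: NaBH4 (0.6 equiv), MeOH, 0 °C
Reagents that add atoms: none
Why: Statistical mono-reduction of a C2-symmetric diester (borohydride ester reduction) gives the hydroxy ester; the two stereocentres (future C2 and C3) come unchanged from D-tartrate.

Step 2
Reactants: 2 methyl (4S,5R)-5-(hydroxymethyl)-2,2-dimethyl-1,3-dioxolane-4-carboxylate
Product: 3 methyl (4S,5S)-5-(iodomethyl)-2,2-dimethyl-1,3-dioxolane-4-carboxylate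
Conditions: I2, PPh3, imidazole, CH2Cl2, 0 → 23 °C
Reagents that add atoms: iodine (II)
Why: Appel-type (Garegg–Samuelsson) iodination of the primary alcohol, which installs the future C4 electrophile without touching a stereocentre.

Step 3
Reactants: 3 methyl (4S,5S)-5-(iodomethyl)-2,2-dimethyl-1,3-dioxolane-4-carboxylate
Product: 5 1-[(4S,5S)-5-(iodomethyl)-2,2-dimethyl-1,3-dioxolan-4-yl]ethan-1-one, via Weinreb amide 4 (not isolated)
Conditions: MeNH(OMe)·HCl, MeMgBr (4 equiv), THF, −20 → 0 °C; aq. NH4Cl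
Reagents that add atoms: methylmagnesium bromide (C[Mg]Br); N,O-dimethylhydroxylamine hydrochloride (CNOC.Cl, retained only in 4)
Why: One-pot Weinreb ketone synthesis; the magnesium amide converts the ester into the N-methoxy-N-methylamide, whose chelated MeMgBr adduct cannot over-add, and the primary iodide is inert to Grignard reagents at this temperature.

Step 4
Reactants: 5 1-[(4S,5S)-5-(iodomethyl)-2,2-dimethyl-1,3-dioxolan-4-yl]ethan-1-one
Product: 6 (2S)-2-[(4S,5S)-5-(iodomethyl)-2,2-dimethyl-1,3-dioxolan-4-yl]but-3-yn-2-ol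
Conditions: HC≡CMgBr, MgBr2·OEt2, CH2Cl2/THF, −78 °C; aq. NH4Cl
Reagents that add atoms: ethynylmagnesium bromide (C#C[Mg]Br)
Why: Grignard addition under Cram-chelate control (Mg bridging the ketone and the α-dioxolane oxygen, attack from the side of the α-H) sets the carbinol (future C1) as 2S; this centre only has to survive until step 17, where it is ionised.

Step 5
Reactants: 7 (R)-lactic acid; 8 pivalaldehyde
Product: 9 (2R,5R)-2-tert-butyl-5-methyl-1,3-dioxolan-4-one
Conditions: TsOH (cat.), H2SO4 (cat.), pentane, reflux, Dean–Stark; crystallise the cis isomer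
Reagents that add atoms: none
Why: Seebach acetalisation (self-regeneration of stereocentres); the cis acetal stores the lactate chirality in the tert-butyl-bearing acetal carbon.

Step 6
Reactants: 10 1,2:5,6-di-O-isopropylidene-α-D-glucofuranose
Product: 11 1,2:5,6-di-O-isopropylidene-α-D-ribo-hexofuranos-3-ulose
Conditions: TEMPO (cat.), KBr (cat.), NaOCl, NaHCO3, CH2Cl2/H2O, 0 °C; dry azeotropically
Reagents that add atoms: none
Why: Anelli (TEMPO/hypochlorite) oxidation of the only free hydroxyl gives the known 3-ulose; sugar C2 and C4 (future C7 and C9) are untouched.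

Step 7
Reactants: 11 1,2:5,6-di-O-isopropylidene-α-D-ribo-hexofuranos-3-ulose; 9 (2R,5R)-2-tert-butyl-5-methyl-1,3-dioxolan-4-one
Product: 13 3-C-[(2R,4S)-2-tert-butyl-4-methyl-5-oxo-1,3-dioxolan-4-yl]-1,2:5,6-di-O-isopropylidene-α-D-allofuranose, via lithium enolate 12 (not isolated)
Conditions: LiN(iPr)2, THF, −78 °C; then 11, −78 → −40 °C; AcOH
Reagents that add atoms: none
Why: Seebach aldol addition; the enolate reacts anti to its tert-butyl group (sets C17, retention relative to lactate) and the ketone is attacked on its exo (β) face anti to the 1,2-acetonide (sets C8 in the allo sense, tertiary OH cis to O2).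

Step 8
Reactants: 13 3-C-[(2R,4S)-2-tert-butyl-4-methyl-5-oxo-1,3-dioxolan-4-yl]-1,2:5,6-di-O-isopropylidene-α-D-allofuranose
Product: 14 3-C-[(2R,4S)-2-tert-butyl-4-methyl-5-oxo-1,3-dioxolan-4-yl]-2,3:5,6-di-O-isopropylidene-β-D-allofuranose (lactol, β anomer drawn)
Conditions: acetone, H2SO4 (cat.), CuSO4, 23 °C
Reagents that add atoms: none
Why: Acid-catalysed acetal migration under thermodynamic control; on allo-configured furanoses the cis-2,3-diol acetonide is the favoured one, so O2 and the tertiary O3 become tied together, the anomeric hydroxyl is freed and no stereocentre changes.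

Step 9
Reactants: 14 3-C-[(2R,4S)-2-tert-butyl-4-methyl-5-oxo-1,3-dioxolan-4-yl]-2,3:5,6-di-O-isopropylidene-β-D-allofuranose
Product: 16 (2Z)-6-O-acetyl-1,2,3-trideoxy-2-iodo-4,5:7,8-di-O-isopropylidene-5-C-[(2R,4S)-2-tert-butyl-4-methyl-5-oxo-1,3-dioxolan-4-yl]-D-allo-oct-2-enitol (C5–C10 vinyl iodide; 9-OAc), via C9 alcohol 15 (not isolated)
Conditions: [Ph3PEt]I, n-BuLi, THF; I2, −78 °C; NaN(SiMe3)2, −78 → −20 °C; 14; then Ac2O, Et3N, DMAP, 0 °C
Reagents that add atoms: ethyltriphenylphosphonium iodide (CC[P+](c1ccccc1)(c1ccccc1)c1ccccc1.[I-]); iodine (II); acetic anhydride (CC(=O)OC(C)=O)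
Why: Stork–Zhao olefination of the lactol's aldehyde form with Ph3P=C(I)CH3 gives the (Z)-2-iodoalkene (iodine cis to C7, so the later C4 substituent gives the 5Z alkene), and the furanose oxygen, released as the only free hydroxyl (C9-OH), is acetylated in the same flask before it can attack the dioxolanone.

Step 10
Reactants: 16 (C5–C10 vinyl iodide 9-acetate)
Product: 17 C5–C10 aldehyde (16 with the terminal acetonide cleaved to the C10 aldehyde; Z-vinyl iodide; 7,8-O-isopropylidene; 8-dioxolanonyl; 9-OAc; C7, C8, C9, C17 as in 27)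
Conditions: H5IO6, EtOAc, 0 → 23 °C
Reagents that add atoms: none
Why: Periodic acid hydrolyses the terminal acetonide faster than the internal one and cleaves the freed 1,2-diol (glycol cleavage) to the C10 aldehyde; C9 is not affected.

Step 11
Reactants: 17 (C5–C10 aldehyde)
Product: 18 C5–C12 (10E)-11-methyl enal (C10=C11(CH3)–CHO; other groups as in 17)
Conditions: Ph3P=C(CH3)CHO, toluene, 80 °C
Reagents that add atoms: 2-(triphenylphosphoranylidene)propanal (CC(C=O)=P(c1ccccc1)(c1ccccc1)c1ccccc1)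
Why: Wittig olefination with a stabilised ylide gives the E-trisubstituted enal (C9 trans to C12), the geometry needed for the later anti addition across C10=C11.

Step 12
Reactants: 18 (C5–C12 enal); 6 (2S)-2-[(4S,5S)-5-(iodomethyl)-2,2-dimethyl-1,3-dioxolan-4-yl]but-3-yn-2-ol (1.5 equiv)
Product: 20 seco-cembranoid (12S)-propargylic alcohol (18 and 6 joined at C12–C13; C5 vinyl iodide and C4 primary iodide as chain ends), via zinc alkynylide 19 (not isolated)
Conditions: (R,R)-ProPhenol (20 mol%), Me2Zn (3 equiv), Ph3P=O (40 mol%), toluene, 0 → 23 °C; aq. NH4Cl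
Reagents that add atoms: none
Why: Trost ProPhenol (dinuclear zinc) asymmetric alkynylation, a method suited to enals, delivers the alkynylzinc to the Re face under reagent control and gives the 12S alcohol (C12 oxygen placed as in 27); the tertiary OH, both iodides and the acetate are inert.

Step 13
Reactants: 20 (seco-cembranoid diiodide)
Product: 21 14-membered cembranoid 13-yne (ring C1–C14; 5Z, 10E; 1-OH; 12-OH; 9-OAc; 2,3- and 7,8-O-isopropylidene; 8-dioxolanonyl)
Conditions: NiBr2·dme (20 mol%), 4,4′-di-tert-butyl-2,2′-bipyridine (24 mol%), Mn powder, NaI, DMA, 25 °C, syringe-pump addition (final 2 mM)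
Reagents that add atoms: none
Why: Proposed new method: macrocyclising version of the nickel-catalysed reductive cross-electrophile coupling of a vinyl iodide with a primary alkyl iodide; the C4 radical is captured by the C5 vinyl-nickel species of the same molecule under pseudo-high dilution, the β-alkoxy radical does not fragment as an organozinc would, vinyl iodide oxidative addition outruns ionisation of the allylic 9-acetate, the Z geometry is retained, and the closest known reaction type is the intermolecular vinyl halide/alkyl halide reductive coupling.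

Step 14
Reactants: 21 (cembranoid 13-yne bis-acetonide)
Product: 22 macrocyclic γ-lactone pentaol (C7–O–C19 lactone; OH at C1, C2, C3, C8, C12, C17; 9-OAc; 13-yne)
Conditions: TFA/H2O/THF (2:1:2), 0 → 23 °C
Reagents that add atoms: none
Why: Acid hydrolysis of both isopropylidene acetals, then translactonisation of the dioxolanone by the freed C7-OH (loss of pivalaldehyde); C9 is blocked as acetate so only C7-OH can close the γ-lactone, and the alkyne keeps the C1 alcohol from ionising.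

Step 15
Reactants: 22 (lactone pentaol)
Product: 23 13-yne tetraacetate (2,3,9,12-tetra-OAc; OH at C1, C8, C17)
Conditions: Ac2O, pyridine, DMAP (cat.), CH2Cl2, 0 °C
Reagents that add atoms: acetic anhydride (CC(=O)OC(C)=O)
Why: Acetylation of the three secondary hydroxyls (C2, C3, C12); the tertiary C1, C8 and C17 hydroxyls are not acylated under these mild conditions.

Step 16
Reactants: 23 (13-yne tetraacetate)
Product: 24 (5Z,10E,13Z)-cembranoid tetraacetate (1S tertiary allylic alcohol; 12R in CIP terms after the alkyne-to-alkene change, same spatial arrangement)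
Conditions: H2 (1 atm), Pd/CaCO3 poisoned with Pb(OAc)2, quinoline, EtOAc, 23 °C
Reagents that add atoms: none
Why: Lindlar semihydrogenation (syn addition) gives the 13Z alkene and so unveils the ionisable Z-allylic tertiary alcohol only now; trisubstituted alkenes and acetates are untouched.

Step 17
Reactants: 24 (5Z,10E,13Z)-cembranoid tetraacetate
Product: 27 CNP0121405.1 (target), via allyl cation 25 (not isolated), via acetoxonium ion 26 (not isolated)
Conditions: TfOH (10 mol%), (CF3)2CHOH/CH2Cl2 (1:4), −40 → 0 °C; then H2O, NaHCO3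
Reagents that add atoms: water (O)
Why: Proposed new method: acid ionises the tertiary Z-allylic C1 alcohol, the E-C10=C11 alkene attacks C1 across the ring through a chair-like six-membered transition state (anti addition across the alkene, C1–O replaced with inversion, Me15 held inside and then axial by allylic strain), the pseudo-axial 12-acetate captures the developing C11 cation as a cis-fused dioxolan-2-ylium ion, and its hydrolysis gives the equatorial tertiary 11-OH and the axial 12-OAc, so C1, C10 and C11 are set relative to C12 in one operation; closest known reaction types are the Johnson allyl-cation-initiated polyene cyclisation, transannular cembranoid cyclisations and Woodward–Prévost acetoxonium hydrolysis.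

**Compound list**

1 | dimethyl (4S,5S)-2,2-dimethyl-1,3-dioxolane-4,5-dicarboxylate | COC(=O)[C@H]1OC(C)(C)O[C@@H]1C(=O)OC | starting material
2 | methyl (4S,5R)-5-(hydroxymethyl)-2,2-dimethyl-1,3-dioxolane-4-carboxylate | COC(=O)[C@H]1OC(C)(C)O[C@@H]1CO | intermediate
3 | methyl (4S,5S)-5-(iodomethyl)-2,2-dimethyl-1,3-dioxolane-4-carboxylate | COC(=O)[C@H]1OC(C)(C)O[C@@H]1CI | intermediate
4 | (4S,5S)-5-(iodomethyl)-N-methoxy-N,2,2-trimethyl-1,3-dioxolane-4-carboxamide | CON(C)C(=O)[C@H]1OC(C)(C)O[C@@H]1CI | intermediate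
5 | 1-[(4S,5S)-5-(iodomethyl)-2,2-dimethyl-1,3-dioxolan-4-yl]ethan-1-one | CC(=O)[C@H]1OC(C)(C)O[C@@H]1CI | intermediate
6 | (2S)-2-[(4S,5S)-5-(iodomethyl)-2,2-dimethyl-1,3-dioxolan-4-yl]but-3-yn-2-ol | C#C[C@@](O)(C)[C@H]1OC(C)(C)O[C@@H]1CI | intermediate
7 | (R)-lactic acid | C[C@@H](O)C(=O)O | starting material
8 | pivalaldehyde | CC(C)(C)C=O | starting material
9 | (2R,5R)-2-tert-butyl-5-methyl-1,3-dioxolan-4-one | C[C@H]1O[C@@H](C(C)(C)C)OC1=O | intermediate
10 | 1,2:5,6-di-O-isopropylidene-α-D-glucofuranose | O[C@@H]1[C@H]2OC(C)(C)O[C@H]2O[C@@H]1[C@H]1COC(C)(C)O1 | starting material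
11 | 1,2:5,6-di-O-isopropylidene-α-D-ribo-hexofuranos-3-ulose | O=C1[C@H]2OC(C)(C)O[C@H]2O[C@@H]1[C@H]1COC(C)(C)O1 | intermediate
12 | lithium (2R)-2-tert-butyl-5-methyl-1,3-dioxol-4-olate (enolate of 9) | CC1=C([O-])O[C@H](C(C)(C)C)O1.[Li+] | intermediate
13 | 3-C-[(2R,4S)-2-tert-butyl-4-methyl-5-oxo-1,3-dioxolan-4-yl]-1,2:5,6-di-O-isopropylidene-α-D-allofuranose | O[C@@]1([C@]3(C)O[C@@H](C(C)(C)C)OC3=O)[C@H]2OC(C)(C)O[C@H]2O[C@@H]1[C@H]1COC(C)(C)O1 | intermediate
14 | 3-C-[(2R,4S)-2-tert-butyl-4-methyl-5-oxo-1,3-dioxolan-4-yl]-2,3:5,6-di-O-isopropylidene-β-D-allofuranose | O[C@@H]1O[C@H]([C@H]2COC(C)(C)O2)[C@@]3([C@]4(C)O[C@@H](C(C)(C)C)OC4=O)OC(C)(C)O[C@@H]13 | intermediate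
15 | (2Z)-1,2,3-trideoxy-2-iodo-4,5:7,8-di-O-isopropylidene-5-C-[(2R,4S)-2-tert-butyl-4-methyl-5-oxo-1,3-dioxolan-4-yl]-D-allo-oct-2-enitol (free C9-OH) | I/C(C)=C\[C@@H]1OC(C)(C)O[C@]1([C@]2(C)O[C@@H](C(C)(C)C)OC2=O)[C@H](O)[C@H]1COC(C)(C)O1 | intermediate
16 | 6-O-acetate of 15 (C5–C10 Z-vinyl iodide, 9-OAc) | I/C(C)=C\[C@@H]1OC(C)(C)O[C@]1([C@]2(C)O[C@@H](C(C)(C)C)OC2=O)[C@H](OC(C)=O)[C@H]1COC(C)(C)O1 | intermediate
17 | C5–C10 aldehyde (Z-vinyl iodide; 7,8-O-isopropylidene; 8-dioxolanonyl; 9-OAc; C10 CHO) | I/C(C)=C\[C@@H]1OC(C)(C)O[C@]1([C@]2(C)O[C@@H](C(C)(C)C)OC2=O)[C@H](OC(C)=O)C=O | intermediate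
18 | C5–C12 (10E)-11-methyl enal (other groups as in 17) | I/C(C)=C\[C@@H]1OC(C)(C)O[C@]1([C@]2(C)O[C@@H](C(C)(C)C)OC2=O)[C@H](OC(C)=O)/C=C(\C)C=O | intermediate
19 | bis(methylzinc) alkynylide–alkoxide of 6 | C[Zn]C#C[C@@](O[Zn]C)(C)[C@H]1OC(C)(C)O[C@@H]1CI | intermediate
20 | seco-cembranoid (12S)-propargylic alcohol with C5 vinyl iodide and C4 alkyl iodide | I/C(C)=C\[C@@H]1OC(C)(C)O[C@]1([C@]2(C)O[C@@H](C(C)(C)C)OC2=O)[C@H](OC(C)=O)/C=C(\C)[C@H](O)C#C[C@@](O)(C)[C@H]1OC(C)(C)O[C@@H]1CI | intermediate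
21 | 14-membered (5Z,10E)-cembranoid 13-yne (1-OH, 12-OH, 9-OAc, 2,3- and 7,8-O-isopropylidene, 8-dioxolanonyl) | C1/C(C)=C\[C@@H]2OC(C)(C)O[C@]2([C@]4(C)O[C@@H](C(C)(C)C)OC4=O)[C@H](OC(C)=O)/C=C(\C)[C@H](O)C#C[C@@](O)(C)[C@H]3OC(C)(C)O[C@@H]31 | intermediate
22 | macrocyclic γ-lactone pentaol (OH at C1, C2, C3, C8, C12, C17; 9-OAc; 13-yne) | C1/C(C)=C\[C@@H]2OC(=O)[C@@](C)(O)[C@@]2(O)[C@H](OC(C)=O)/C=C(\C)[C@H](O)C#C[C@@](O)(C)[C@@H](O)[C@@H]1O | intermediate
23 | 13-yne 2,3,9,12-tetraacetate (OH at C1, C8, C17) | C1/C(C)=C\[C@@H]2OC(=O)[C@@](C)(O)[C@@]2(O)[C@H](OC(C)=O)/C=C(\C)[C@H](OC(C)=O)C#C[C@@](O)(C)[C@@H](OC(C)=O)[C@@H]1OC(C)=O | intermediate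
24 | (5Z,10E,13Z)-cembranoid 2,3,9,12-tetraacetate (cyclisation precursor) | C1/C(C)=C\[C@@H]2OC(=O)[C@@](C)(O)[C@@]2(O)[C@H](OC(C)=O)/C=C(\C)[C@H](OC(C)=O)/C=C\[C@@](O)(C)[C@@H](OC(C)=O)[C@@H]1OC(C)=O | intermediate
25 | C1/C13 allyl cation of 24 | C1/C(C)=C\[C@@H]2OC(=O)[C@@](C)(O)[C@@]2(O)[C@H](OC(C)=O)/C=C(\C)[C@H](OC(C)=O)/C=C\[C+](C)[C@@H](OC(C)=O)[C@@H]1OC(C)=O | intermediate
26 | briarane 11,12-acetoxonium (2-methyl-1,3-dioxolan-2-ylium) ion | CC(=O)O[C@@H]1[C@H]2[C@]3(C)OC(C)=[O+][C@@H]3C=C[C@]2(C)[C@@H](OC(C)=O)[C@H](OC(C)=O)C/C(C)=C\[C@@H]2OC(=O)[C@@](C)(O)[C@]21O | intermediate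
27 | CNP0121405.1 | CC(=O)O[C@@H]1[C@H]2[C@](C)(O)[C@H](OC(C)=O)C=C[C@]2(C)[C@@H](OC(C)=O)[C@H](OC(C)=O)C/C(C)=C\[C@@H]2OC(=O)[C@@](C)(O)[C@]21O | target

**Step count and risks**

Total step count: 17. Longest linear sequence: 12 steps (steps 6–17, from 10).

The three steps most likely to fail:

Step 17 (transannular closure). The C11 cation may be intercepted by the free C8-OH (tetrahydrofuran), the C1 cation may be held by the 2-acetate, the bis-allylic 12-acetate may ionise, or the macrocycle may not reach the chair. The fallback sets out from 21 and runs the closure before the polyol and lactone are unmasked. Acetylation of 21 gives the macrocyclic 9,12-diacetate F1. Lindlar reduction gives the 13Z alkene F2, in which every hydroxyl except C1-OH is masked and the 2,3-acetonide cannot participate. The same TfOH/(CF3)2CHOH treatment gives the briarane bis-acetonide F3. Aqueous TFA then removes both acetonides and closes the lactone to the 2,3-diol F4, and Ac2O/pyridine acetylates C2 and C3, coming back to the route at 27 (one step longer).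

Step 13 (macrocyclising sp2–sp3 coupling). The fallback moves the ring closure to C12–C13 and sets out from 5 and 16. LiC≡CSiMe3 adds to 5 (chelation control) to give the TMS-alkyne iodide F5. Under the same nickel conditions, now bimolecular and with no allylic acetate yet present, F5 (1.5 equiv) couples with 16 to give the open-chain coupled product F6. H5IO6 gives the aldehyde F7, Ph3P=C(CH3)CHO gives the enal F8, and NIS with AgNO3 (cat.) gives the iodoalkyne F9. A high-dilution Nozaki–Hiyama–Kishi alkynylation (CrCl2, NiCl2 cat., chiral sulfonamide ligand, THF) closes the 14-membered ring and comes back to the route at 21. The C12 configuration must be checked at this point, because it is then set in the ring closure.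

Step 9 (Stork–Zhao olefination of a lactol next to a base-sensitive dioxolanone). The fallback sets out from 14 and builds the Z-haloalkene under neutral conditions. Ramirez olefination (CBr4, PPh3, Zn, CH2Cl2) of the lactol gives the gem-dibromoalkene alcohol F10. Acetylation gives the 9-acetate F11. Pd(PPh3)4-catalysed Negishi coupling with MeZnCl occurs at the bromide trans to C7 and gives the (Z)-vinyl bromide F12. Halogen exchange (CuI, NaI, N,N′-dimethylethylenediamine, dioxane, 110 °C) then comes back to the route at 16.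

Further compounds
F1 | step 17 | macrocyclic 13-yne 9,12-diacetate bis-acetonide (21 acetylated at C12) | C1/C(C)=C\[C@@H]2OC(C)(C)O[C@]2([C@]4(C)O[C@@H](C(C)(C)C)OC4=O)[C@H](OC(C)=O)/C=C(\C)[C@H](OC(C)=O)C#C[C@@](O)(C)[C@H]3OC(C)(C)O[C@@H]31
F2 | step 17 | (13Z)-ene 9,12-diacetate bis-acetonide | C1/C(C)=C\[C@@H]2OC(C)(C)O[C@]2([C@]4(C)O[C@@H](C(C)(C)C)OC4=O)[C@H](OC(C)=O)/C=C(\C)[C@H](OC(C)=O)/C=C\[C@@](O)(C)[C@H]3OC(C)(C)O[C@@H]31
F3 | step 17 | briarane bis-acetonide (11-OH, 9,12-di-OAc, 2,3- and 7,8-O-isopropylidene, 8-dioxolanonyl) | CC(=O)O[C@@H]1[C@H]2[C@](C)(O)[C@H](OC(C)=O)C=C[C@]2(C)[C@H]3OC(C)(C)O[C@@H]3C/C(C)=C\[C@@H]2OC(C)(C)O[C@@]21[C@]4(C)O[C@@H](C(C)(C)C)OC4=O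
F4 | step 17 | 2,3-di-O-deacetyl target (briarane lactone 2,3-diol) | CC(=O)O[C@@H]1[C@H]2[C@](C)(O)[C@H](OC(C)=O)C=C[C@]2(C)[C@@H](O)[C@H](O)C/C(C)=C\[C@@H]2OC(=O)[C@@](C)(O)[C@]21O
F5 | step 13 | (2S)-2-[(4S,5S)-5-(iodomethyl)-2,2-dimethyl-1,3-dioxolan-4-yl]-4-(trimethylsilyl)but-3-yn-2-ol | C[Si](C)(C)C#C[C@@](O)(C)[C@H]1OC(C)(C)O[C@@H]1CI
F6 | step 13 | open-chain C4–C5 coupled product (TMS-alkyne; terminal acetonide; 9-OAc) | C[Si](C)(C)C#C[C@@](O)(C)[C@H]1OC(C)(C)O[C@@H]1C/C(C)=C\[C@@H]1OC(C)(C)O[C@]1([C@]2(C)O[C@@H](C(C)(C)C)OC2=O)[C@H](OC(C)=O)[C@H]1COC(C)(C)O1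
F7 | step 13 | C10 aldehyde of F6 | C[Si](C)(C)C#C[C@@](O)(C)[C@H]1OC(C)(C)O[C@@H]1C/C(C)=C\[C@@H]1OC(C)(C)O[C@]1([C@]2(C)O[C@@H](C(C)(C)C)OC2=O)[C@H](OC(C)=O)C=O
F8 | step 13 | (10E)-enal TMS-alkyne | C[Si](C)(C)C#C[C@@](O)(C)[C@H]1OC(C)(C)O[C@@H]1C/C(C)=C\[C@@H]1OC(C)(C)O[C@]1([C@]2(C)O[C@@H](C(C)(C)C)OC2=O)[C@H](OC(C)=O)/C=C(\C)C=O
F9 | step 13 | (10E)-enal iodoalkyne | IC#C[C@@](O)(C)[C@H]1OC(C)(C)O[C@@H]1C/C(C)=C\[C@@H]1OC(C)(C)O[C@]1([C@]2(C)O[C@@H](C(C)(C)C)OC2=O)[C@H](OC(C)=O)/C=C(\C)C=O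
F10 | step 9 | gem-dibromoalkene alcohol (C5Br2=C6; free C9-OH) | BrC(Br)=C[C@@H]1OC(C)(C)O[C@]1([C@]2(C)O[C@@H](C(C)(C)C)OC2=O)[C@H](O)[C@H]1COC(C)(C)O1
F11 | step 9 | gem-dibromoalkene 9-acetate | BrC(Br)=C[C@@H]1OC(C)(C)O[C@]1([C@]2(C)O[C@@H](C(C)(C)C)OC2=O)[C@H](OC(C)=O)[C@H]1COC(C)(C)O1
F12 | step 9 | (Z)-vinyl bromide 9-acetate (bromo analogue of 16) | Br/C(C)=C\[C@@H]1OC(C)(C)O[C@]1([C@]2(C)O[C@@H](C(C)(C)C)OC2=O)[C@H](OC(C)=O)[C@H]1COC(C)(C)O1
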